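## Retrosynthetic overview

1. Numbering runs from C1 (alkyne CH) to C15 (CH3). The oxolane is O(a), C6, C7, C8, C9 and the oxepane is C7, O(b), C12, C11, C10, C9, C8. The enyne is completed last from a C6 propargyl group (iodoalkyne, (Z)-iodoalkene, Sonogashira coupling).
2. Enabling feature: the C9–O(a) bond and the C10–Br bond are vicinal and anti, which is the signature of an oxonium opening. The 2,7-dioxabicyclo[4.2.1]nonane is therefore cut back to a 2,6-dioxabicyclo[3.2.2]nonan-9-ol in which O(a) joins C6 and C10 (an oxane) and the C9–O bond is antiperiplanar to C10–O(a). A 1,2-shift of O(a) from C10 to C9, with bromide entering at C10, contracts the oxane to the oxolane.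
3. The [3.2.2] bicycle comes from an all-cis 2,6-dialkyloxane-3,5-diol derivative by 7-exo bromoetherification of the (E)-C12=C13 alkene with the C7 hydroxyl, which sets C12 and C13–Br.
4. The all-cis oxane comes from a furan: Keck propargylation (C6), Achmatowicz ring expansion, Kishi reduction (C10), CBS reduction (C7), directed epoxidation and trans-diaxial hydride opening (C9).
5. Ring order: furan, then pyranone/oxane, then the oxepane bridge, then the oxolane by contraction of the oxane.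

Key step: step 12

Remark: compounds 1, 2, 5 and 22 are taken as purchased; locants C5–C15 and the labels O(a)/O(b) in the text refer to the target numbering given above.

## Route

Step 1
Reactants: 1 2-(diethoxymethyl)furan; 2 (2E)-1-bromopent-2-ene
Product: 4 5-[(2E)-pent-2-en-1-yl]furan-2-carbaldehyde, via alkylated acetal 3 (not isolated)
Conditions: n-BuLi, THF, −78 → 0 °C; then 2, −78 °C → rt; then 1 M HCl, rt
Reagents that add atoms: water, O
Why: Directed C5 lithiation of the furan acetal, SN2 alkylation by the primary allylic bromide with retention of the E geometry, then acetal hydrolysis; no stereocentre is formed.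

Step 2
Reactants: 4 5-[(2E)-pent-2-en-1-yl]furan-2-carbaldehyde; 5 tributyl(propa-1,2-dien-1-yl)stannane
Product: 6 (1R)-1-{5-[(2E)-pent-2-en-1-yl]furan-2-yl}but-3-yn-1-ol
Conditions: (R)-BINOL (20 mol %), Ti(OiPr)4 (10 mol %), 4 Å molecular sieves, CH2Cl2, −20 °C
Reagents that add atoms: none
Why: Keck asymmetric propargylation (SE2' addition of the allenylstannane to the aldehyde bound to the BINOL–titanium complex) should set the carbinol centre that becomes C6 as (R), as known for aryl aldehydes with (R)-BINOL.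

Step 3
Reactants: 6 (1R)-1-{5-[(2E)-pent-2-en-1-yl]furan-2-yl}but-3-yn-1-ol
Product: 7 (2R)-6-hydroxy-6-[(2E)-pent-2-en-1-yl]-2-(prop-2-yn-1-yl)-2H-pyran-3(6H)-one (mixture at the hemiketal carbon)
Conditions: NBS, NaHCO3, NaOAc, THF/H2O (4:1), 0 °C
Reagents that add atoms: water, O
Why: Achmatowicz rearrangement; the electron-rich furan is oxidised much faster than the isolated alkene or alkyne, the ene-dione recloses on the carbinol oxygen, and C6 is untouched.

Step 4
Reactants: 7 (2R)-6-hydroxy-6-[(2E)-pent-2-en-1-yl]-2-(prop-2-yn-1-yl)-2H-pyran-3(6H)-one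
Product: 8 (2R,6S)-6-[(2E)-pent-2-en-1-yl]-2-(prop-2-yn-1-yl)-2H-pyran-3(6H)-one
Conditions: Et3SiH, CF3CO2H, CH2Cl2, −40 °C
Reagents that add atoms: none
Why: Kishi reduction (ionic hydrogenation of the hemiketal); axial hydride delivery to the cyclic oxocarbenium ion should give the 2,6-cis isomer and so set C10 as (S) relative to C6.

Step 5
Reactants: 8 (2R,6S)-6-[(2E)-pent-2-en-1-yl]-2-(prop-2-yn-1-yl)-2H-pyran-3(6H)-one
Product: 9 (2R,3R,6S)-6-[(2E)-pent-2-en-1-yl]-2-(prop-2-yn-1-yl)-3,6-dihydro-2H-pyran-3-ol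
Conditions: 2-methyl-CBS-oxazaborolidine (20 mol %; the enantiomer that gives all-cis 9), catecholborane, toluene, −78 °C; aqueous NaOH work-up
Reagents that add atoms: none
Why: CBS reduction; catalyst-controlled 1,2-hydride delivery (alkenyl arm as the large group) should give the pseudo-axial C7 alcohol cis to the propargyl group, overriding the substrate's modest preference for the trans alcohol.

Step 6
Reactants: 9 (2R,3R,6S)-6-[(2E)-pent-2-en-1-yl]-2-(prop-2-yn-1-yl)-3,6-dihydro-2H-pyran-3-ol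
Product: 10 (1R,2S,4R,5S,6S)-2-[(2E)-pent-2-en-1-yl]-4-(prop-2-yn-1-yl)-3,7-dioxabicyclo[4.1.0]heptan-5-ol
Conditions: VO(acac)2 (5 mol %), t-BuOOH, CH2Cl2, 0 °C
Reagents that add atoms: tert-butyl hydroperoxide, CC(C)(C)OO
Why: Hydroxyl-directed epoxidation; the vanadium alkoxide delivers oxygen syn to the allylic hydroxyl, setting C8 and C9 on the face of both side chains, and the remote alkene and alkyne are not directed.

Step 7
Reactants: 10 (1R,2S,4R,5S,6S)-2-[(2E)-pent-2-en-1-yl]-4-(prop-2-yn-1-yl)-3,7-dioxabicyclo[4.1.0]heptan-5-ol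
Product: 11 triethyl{[(1R,2S,4R,5S,6R)-2-[(2E)-pent-2-en-1-yl]-4-(prop-2-yn-1-yl)-3,7-dioxabicyclo[4.1.0]heptan-5-yl]oxy}silane
Conditions: Et3SiCl, imidazole, CH2Cl2, 0 °C
Reagents that add atoms: chlorotriethylsilane, CC[Si](Cl)(CC)CC
Why: Standard silylation of the secondary alcohol, so that the next step leaves the C9 hydroxyl as the only free one; no stereocentre changes.

Step 8
Reactants: 11 triethyl{[(1R,2S,4R,5S,6R)-2-[(2E)-pent-2-en-1-yl]-4-(prop-2-yn-1-yl)-3,7-dioxabicyclo[4.1.0]heptan-5-yl]oxy}silane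
Product: 12 (2S,3S,5R,6R)-2-[(2E)-pent-2-en-1-yl]-6-(prop-2-yn-1-yl)-5-[(triethylsilyl)oxy]oxan-3-ol
Conditions: LiAlH4, THF, 0 °C → rt
Reagents that add atoms: none
Why: Fürst–Plattner trans-diaxial epoxide opening; hydride should attack C8 through the chair that keeps both side chains equatorial, leaving the axial C9 hydroxyl with the epoxide configuration and an all-cis oxane.

Step 9
Reactants: 12 (2S,3S,5R,6R)-2-[(2E)-pent-2-en-1-yl]-6-(prop-2-yn-1-yl)-5-[(triethylsilyl)oxy]oxan-3-ol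
Product: 14 (2S,3S,5R,6R)-5-hydroxy-2-[(2E)-pent-2-en-1-yl]-6-(prop-2-yn-1-yl)oxan-3-yl acetate, via silyl ether acetate 13 (not isolated)
Conditions: Ac2O, pyridine, DMAP (cat.), CH2Cl2, rt; then HF·pyridine, pyridine, THF, 0 °C
Reagents that add atoms: acetic anhydride, CC(=O)OC(C)=O
Why: Acetylation masks the C9 oxygen as a non-nucleophilic ester (a free C9 hydroxyl would close a five-membered ring onto C12 in the next step), and buffered fluoride desilylation frees the C7 hydroxyl under non-basic conditions that should not move the acetyl group.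

Step 10
Reactants: 14 (2S,3S,5R,6R)-5-hydroxy-2-[(2E)-pent-2-en-1-yl]-6-(prop-2-yn-1-yl)oxan-3-yl acetate
Product: 15 (1R,3R,5S,7R,9S)-3-[(1S)-1-bromopropyl]-7-(prop-2-yn-1-yl)-2,6-dioxabicyclo[3.2.2]nonan-9-yl acetate
Conditions: Et2SBr·SbCl5Br, MeNO2, −25 °C
Reagents that add atoms: bromodiethylsulfonium bromopentachloroantimonate, CC[S+](Br)CC.Cl[Sb-](Cl)(Cl)(Cl)(Cl)Br
Why: Bromoetherification; the C7 hydroxyl should add 7-exo to the bromonium ion of the (E)-alkene anti to bromine, which fixes the C12–O/C13–Br relationship as (12R,13S) when the bromopropyl arm lies on the C8–C9 side away from the C6 propargyl group, while the oxane oxygen (four-membered closure) and the acetate cannot compete.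

Step 11
Reactants: 15 (1R,3R,5S,7R,9S)-3-[(1S)-1-bromopropyl]-7-(prop-2-yn-1-yl)-2,6-dioxabicyclo[3.2.2]nonan-9-yl acetate
Product: 16 (1R,3R,5S,7R,9S)-3-[(1S)-1-bromopropyl]-7-(prop-2-yn-1-yl)-2,6-dioxabicyclo[3.2.2]nonan-9-ol
Conditions: K2CO3, MeOH, 0 °C
Reagents that add atoms: none
Why: Base-catalysed transesterification of the acetate; the secondary bromide next to an ether (not a free hydroxyl) should survive, and no stereocentre changes.

Step 12
Reactants: 16 (1R,3R,5S,7R,9S)-3-[(1S)-1-bromopropyl]-7-(prop-2-yn-1-yl)-2,6-dioxabicyclo[3.2.2]nonan-9-ol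
Product: 19 (1R,3R,5R,6R,8R)-5-bromo-3-[(1S)-1-bromopropyl]-8-(prop-2-yn-1-yl)-2,7-dioxabicyclo[4.2.1]nonane, via triflate 17 (not isolated), via bridged oxonium triflate 18 (not isolated)
Conditions: Tf2O, 2,6-di-tert-butyl-4-methylpyridine, CH2Cl2, −78 °C; then Bu4NBr, −78 → 0 °C
Reagents that add atoms: tetrabutylammonium bromide, CCCC[N+](CCCC)(CCCC)CCCC.[Br-]
Why: Triflation of the C9 hydroxyl gives a leaving group antiperiplanar to the C10–O bond of the boat-locked oxane, so the ring oxygen shifts from C10 to C9 as triflate leaves (a Wagner–Meerwein-type 1,2-oxygen shift through an oxygen-bridged oxonium ion) and bromide then opens the three-membered oxonium ring at C10 from the rear; the oxane (O, C6, C7, C8, C9, C10) contracts to the oxolane (O, C6, C7, C8, C9) and the 2,6-dioxabicyclo[3.2.2]nonane becomes the 2,7-dioxabicyclo[4.2.1]nonane. The closest known reaction types are the oxonium-mediated ring-size changes of β-sulfonyloxy cyclic ethers (oxolane–oxane interconversion through 1-oxoniabicyclo[3.1.0]hexanes) and the 2-oxabicyclo[2.2.2]octane to 6-oxabicyclo[3.2.1]octane rearrangement. The oxolane closes by 3-exo-tet attack of the ring oxygen on C9 (neighbouring-group participation), after which the old O–C10 bond is cleaved by bromide. C9 is inverted by the internal oxygen and C10 by bromide, so both new centres (9R,10R) follow stereospecifically from the (9S,10S) configuration of 16. The step needs bromide to enter at C10 rather than displace the triflate directly at C9 or return to C9; this should be secured because backside attack at C9 is shielded by the bicyclic cage (as at C2 of a bicyclo[2.2.2]octane), bromide is added only after the triflate has formed, and attack at C10 releases the strained boat oxane whereas attack at C9 restores it.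

Step 13
Reactants: 19 (1R,3R,5R,6R,8R)-5-bromo-3-[(1S)-1-bromopropyl]-8-(prop-2-yn-1-yl)-2,7-dioxabicyclo[4.2.1]nonane
Product: 20 (1R,3R,5R,6R,8R)-5-bromo-3-[(1S)-1-bromopropyl]-8-(3-iodoprop-2-yn-1-yl)-2,7-dioxabicyclo[4.2.1]nonane
Conditions: N-iodomorpholine hydroiodide, CuI (5 mol %), THF, rt
Reagents that add atoms: N-iodomorpholine hydroiodide, IN1CCOCC1.I
Why: Copper-acetylide-mediated iodination of the terminal alkyne under near-neutral conditions, without silver salts or strong base that could ionise or eliminate the β-bromo ethers; no stereocentre changes.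

Step 14
Reactants: 20 (1R,3R,5R,6R,8R)-5-bromo-3-[(1S)-1-bromopropyl]-8-(3-iodoprop-2-yn-1-yl)-2,7-dioxabicyclo[4.2.1]nonane
Product: 21 (1R,3R,5R,6R,8R)-5-bromo-3-[(1S)-1-bromopropyl]-8-[(2Z)-3-iodoprop-2-en-1-yl]-2,7-dioxabicyclo[4.2.1]nonane
Conditions: 2-nitrobenzenesulfonohydrazide, Et3N, THF/i-PrOH, rt
Reagents that add atoms: none
Why: Diimide reduction; concerted syn delivery of two hydrogens to the 1-iodoalkyne should give the (Z)-iodoalkene, and alkyl bromides are inert to diimide.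

Step 15
Reactants: 21 (1R,3R,5R,6R,8R)-5-bromo-3-[(1S)-1-bromopropyl]-8-[(2Z)-3-iodoprop-2-en-1-yl]-2,7-dioxabicyclo[4.2.1]nonane; 22 ethynyltrimethylsilane
Product: 23 (1R,3R,5R,6R,8R)-5-bromo-3-[(1S)-1-bromopropyl]-8-[(2Z)-5-(trimethylsilyl)pent-2-en-4-yn-1-yl]-2,7-dioxabicyclo[4.2.1]nonane
Conditions: Pd(PPh3)4 (5 mol %), CuI (10 mol %), Et2NH, THF, rt
Reagents that add atoms: none
Why: Sonogashira coupling of the alkenyl iodide proceeds with retention of the Z geometry, and secondary alkyl bromides do not undergo oxidative addition under these conditions.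

Step 16
Reactants: 23 (1R,3R,5R,6R,8R)-5-bromo-3-[(1S)-1-bromopropyl]-8-[(2Z)-5-(trimethylsilyl)pent-2-en-4-yn-1-yl]-2,7-dioxabicyclo[4.2.1]nonane
Product: 24 (1R,3R,5R,6R,8R)-5-bromo-3-[(1S)-1-bromopropyl]-8-[(2Z)-pent-2-en-4-yn-1-yl]-2,7-dioxabicyclo[4.2.1]nonane (target CNP0289066.1)
Conditions: K2CO3, MeOH, rt
Reagents that add atoms: none
Why: Methanolysis of the alkynyl C–Si bond (protodesilylation) under mild base that should leave both secondary bromides and all six stereocentres untouched.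

## Compound list

1 | 2-(diethoxymethyl)furan | CCOC(OCC)c1ccco1 | starting material
2 | (2E)-1-bromopent-2-ene | CC/C=C/CBr | starting material
3 | 2-(diethoxymethyl)-5-[(2E)-pent-2-en-1-yl]furan | CCOC(OCC)c1ccc(C/C=C/CC)o1 | intermediate
4 | 5-[(2E)-pent-2-en-1-yl]furan-2-carbaldehyde | O=Cc1ccc(C/C=C/CC)o1 | intermediate
5 | tributyl(propa-1,2-dien-1-yl)stannane | C=C=C[Sn](CCCC)(CCCC)CCCC | starting material
6 | (1R)-1-{5-[(2E)-pent-2-en-1-yl]furan-2-yl}but-3-yn-1-ol | C#CC[C@@H](O)c1ccc(C/C=C/CC)o1 | intermediate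
7 | (2R)-6-hydroxy-6-[(2E)-pent-2-en-1-yl]-2-(prop-2-yn-1-yl)-2H-pyran-3(6H)-one, mixture at the hemiketal carbon | C#CC[C@H]1OC(O)(C/C=C/CC)C=CC1=O | intermediate
8 | (2R,6S)-6-[(2E)-pent-2-en-1-yl]-2-(prop-2-yn-1-yl)-2H-pyran-3(6H)-one, 2,6-cis | C#CC[C@H]1O[C@@H](C/C=C/CC)C=CC1=O | intermediate
9 | (2R,3R,6S)-6-[(2E)-pent-2-en-1-yl]-2-(prop-2-yn-1-yl)-3,6-dihydro-2H-pyran-3-ol, all-cis | C#CC[C@H]1O[C@@H](C/C=C/CC)C=C[C@H]1O | intermediate
10 | (1R,2S,4R,5S,6S)-2-[(2E)-pent-2-en-1-yl]-4-(prop-2-yn-1-yl)-3,7-dioxabicyclo[4.1.0]heptan-5-ol, epoxide cis to OH and both side chains | C#CC[C@H]1O[C@@H](C/C=C/CC)[C@H]2O[C@H]2[C@H]1O | intermediate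
11 | triethyl{[(1R,2S,4R,5S,6R)-2-[(2E)-pent-2-en-1-yl]-4-(prop-2-yn-1-yl)-3,7-dioxabicyclo[4.1.0]heptan-5-yl]oxy}silane | C#CC[C@H]1O[C@@H](C/C=C/CC)[C@H]2O[C@H]2[C@H]1O[Si](CC)(CC)CC | intermediate
12 | (2S,3S,5R,6R)-2-[(2E)-pent-2-en-1-yl]-6-(prop-2-yn-1-yl)-5-[(triethylsilyl)oxy]oxan-3-ol, all-cis | C#CC[C@H]1O[C@@H](C/C=C/CC)[C@@H](O)C[C@H]1O[Si](CC)(CC)CC | intermediate
13 | (2S,3S,5R,6R)-2-[(2E)-pent-2-en-1-yl]-6-(prop-2-yn-1-yl)-5-[(triethylsilyl)oxy]oxan-3-yl acetate | C#CC[C@H]1O[C@@H](C/C=C/CC)[C@@H](OC(C)=O)C[C@H]1O[Si](CC)(CC)CC | intermediate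
14 | (2S,3S,5R,6R)-5-hydroxy-2-[(2E)-pent-2-en-1-yl]-6-(prop-2-yn-1-yl)oxan-3-yl acetate | C#CC[C@H]1O[C@@H](C/C=C/CC)[C@@H](OC(C)=O)C[C@H]1O | intermediate
15 | (1R,3R,5S,7R,9S)-3-[(1S)-1-bromopropyl]-7-(prop-2-yn-1-yl)-2,6-dioxabicyclo[3.2.2]nonan-9-yl acetate | C#CC[C@H]1O[C@H]2C[C@H]([C@@H](Br)CC)O[C@@H]1C[C@@H]2OC(C)=O | intermediate
16 | (1R,3R,5S,7R,9S)-3-[(1S)-1-bromopropyl]-7-(prop-2-yn-1-yl)-2,6-dioxabicyclo[3.2.2]nonan-9-ol | C#CC[C@H]1O[C@H]2C[C@H]([C@@H](Br)CC)O[C@@H]1C[C@@H]2O | intermediate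
17 | (1R,3R,5S,7R,9S)-3-[(1S)-1-bromopropyl]-7-(prop-2-yn-1-yl)-2,6-dioxabicyclo[3.2.2]nonan-9-yl trifluoromethanesulfonate | C#CC[C@H]1O[C@H]2C[C@H]([C@@H](Br)CC)O[C@@H]1C[C@@H]2OS(=O)(=O)C(F)(F)F | intermediate
18 | tricyclic oxonium triflate in which the former oxane oxygen is bonded to C6, C9 and C10 (oxiranium fused across C9–C10) | C#CC[C@H]1[O+]2[C@@H]3C[C@H]1O[C@@H]([C@@H](Br)CC)C[C@H]23.[O-]S(=O)(=O)C(F)(F)F | intermediate
19 | (1R,3R,5R,6R,8R)-5-bromo-3-[(1S)-1-bromopropyl]-8-(prop-2-yn-1-yl)-2,7-dioxabicyclo[4.2.1]nonane | C#CC[C@H]1O[C@@H]2C[C@H]1O[C@@H]([C@@H](Br)CC)C[C@H]2Br | intermediate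
20 | (1R,3R,5R,6R,8R)-5-bromo-3-[(1S)-1-bromopropyl]-8-(3-iodoprop-2-yn-1-yl)-2,7-dioxabicyclo[4.2.1]nonane | IC#CC[C@H]1O[C@@H]2C[C@H]1O[C@@H]([C@@H](Br)CC)C[C@H]2Br | intermediate
21 | (1R,3R,5R,6R,8R)-5-bromo-3-[(1S)-1-bromopropyl]-8-[(2Z)-3-iodoprop-2-en-1-yl]-2,7-dioxabicyclo[4.2.1]nonane | I/C=C\C[C@H]1O[C@@H]2C[C@H]1O[C@@H]([C@@H](Br)CC)C[C@H]2Br | intermediate
22 | ethynyltrimethylsilane | C#C[Si](C)(C)C | starting material
23 | (1R,3R,5R,6R,8R)-5-bromo-3-[(1S)-1-bromopropyl]-8-[(2Z)-5-(trimethylsilyl)pent-2-en-4-yn-1-yl]-2,7-dioxabicyclo[4.2.1]nonane | C[Si](C)(C)C#C/C=C\C[C@H]1O[C@@H]2C[C@H]1O[C@@H]([C@@H](Br)CC)C[C@H]2Br | intermediate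
24 | (1R,3R,5R,6R,8R)-5-bromo-3-[(1S)-1-bromopropyl]-8-[(2Z)-pent-2-en-4-yn-1-yl]-2,7-dioxabicyclo[4.2.1]nonane | C#C/C=C\C[C@H]1O[C@@H]2C[C@H]1O[C@@H]([C@@H](Br)CC)C[C@H]2Br | target

## Step count and risks

Total step count: 16. Longest linear sequence: 16 steps (1 → 24; compounds 2, 5 and 22 are purchased).

Steps most likely to fail:

1. Step 10 (bridging bromoetherification). The seven-membered closure has to pass through a boat-like oxane, so it may be slow enough for the bromonium ion to be intercepted by chloride from the counter-ion or by the alkyne, and the facial selectivity at C12 rests on substrate control alone. Fallback, from 14 back to 15: Shi epoxidation of the (E)-alkene with the enantiomer of the fructose-derived ketone (Oxone (2KHSO5·KHSO4·K2SO4), K2CO3, MeCN/dimethoxymethane/aqueous buffer, 0 °C) should give, under reagent control, (2S,3S,5R,6R)-2-{[(2S,3S)-3-ethyloxiran-2-yl]methyl}-5-hydroxy-6-(prop-2-yn-1-yl)oxan-3-yl acetate F1. Camphorsulfonic acid in CH2Cl2 then drives 7-exo opening of the epoxide by the C7 hydroxyl with inversion at C12 to (1R,3R,5S,7R,9S)-3-[(1S)-1-hydroxypropyl]-7-(prop-2-yn-1-yl)-2,6-dioxabicyclo[3.2.2]nonan-9-yl acetate F2, with no halide present to divert the electrophile. Because this alcohol has the configuration that a direct inverting bromination would turn into the wrong C13 epimer, it is oxidised with Dess–Martin periodinane to (1R,3R,5S,7R,9S)-3-propanoyl-7-(prop-2-yn-1-yl)-2,6-dioxabicyclo[3.2.2]nonan-9-yl acetate F3. Reduction with LiBH(s-Bu)3 at −78 °C (Felkin–Anh, syn to the ring oxygen) gives (1R,3R,5S,7R,9S)-3-[(1R)-1-hydroxypropyl]-7-(prop-2-yn-1-yl)-2,6-dioxabicyclo[3.2.2]nonan-9-yl acetate F4. Bromination with CBr4 and P(n-Oct)3 (toluene, 70 °C, inversion at C13) returns to 15.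

2. Step 12 (key ring contraction). Bromide may displace the triflate directly at C9 without the oxygen shift, or capture the oxonium ion at C9 and so return to the bicyclo[3.2.2] skeleton. Fallback, from 16 back to 19: the triflate 17 is formed as before but allowed to ionise with no good nucleophile present, and the oxonium ion 18 is quenched with water (Tf2O, 2,6-di-tert-butyl-4-methylpyridine, CH2Cl2, −78 → 0 °C; then H2O/THF). This should give the ring-contracted alcohol (1R,3R,5R,6R,8R)-3-[(1S)-1-bromopropyl]-8-(prop-2-yn-1-yl)-2,7-dioxabicyclo[4.2.1]nonan-5-ol F5, with the hydroxyl anti to the oxolane oxygen. Dess–Martin oxidation gives (1R,3R,6R,8R)-3-[(1S)-1-bromopropyl]-8-(prop-2-yn-1-yl)-2,7-dioxabicyclo[4.2.1]nonan-5-one F6. LiBH(s-Bu)3 (THF, −78 °C) should add hydride anti to the C9–O bond and from the open face to give the epimer (1R,3R,5S,6R,8R)-3-[(1S)-1-bromopropyl]-8-(prop-2-yn-1-yl)-2,7-dioxabicyclo[4.2.1]nonan-5-ol F7. Its C–O bond is no longer antiperiplanar to the ring oxygen, so CBr4/P(n-Oct)3 (toluene, 70 °C) should brominate by plain SN2 inversion to 19.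

3. Step 5 (CBS reduction). A mismatched catalyst–substrate pairing or competing conjugate reduction may erode the facial selectivity at C7. Fallback, from 8 back to 9: Luche reduction (NaBH4, CeCl3·7H2O, MeOH, −78 °C; axial hydride attack) gives the trans alcohol (2R,3S,6S)-6-[(2E)-pent-2-en-1-yl]-2-(prop-2-yn-1-yl)-3,6-dihydro-2H-pyran-3-ol F8. Mitsunobu inversion (4-nitrobenzoic acid, PPh3, diisopropyl azodicarboxylate, THF, 0 °C) gives (2R,3R,6S)-6-[(2E)-pent-2-en-1-yl]-2-(prop-2-yn-1-yl)-3,6-dihydro-2H-pyran-3-yl 4-nitrobenzoate F9. Methanolysis (K2CO3, MeOH) returns to 9.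

Further compounds
F1 | step 10 | (2S,3S,5R,6R)-2-{[(2S,3S)-3-ethyloxiran-2-yl]methyl}-5-hydroxy-6-(prop-2-yn-1-yl)oxan-3-yl acetate | C#CC[C@H]1O[C@@H](C[C@@H]2O[C@H]2CC)[C@@H](OC(C)=O)C[C@H]1O
F2 | step 10 | (1R,3R,5S,7R,9S)-3-[(1S)-1-hydroxypropyl]-7-(prop-2-yn-1-yl)-2,6-dioxabicyclo[3.2.2]nonan-9-yl acetate | C#CC[C@H]1O[C@H]2C[C@H]([C@@H](O)CC)O[C@@H]1C[C@@H]2OC(C)=O
F3 | step 10 | (1R,3R,5S,7R,9S)-3-propanoyl-7-(prop-2-yn-1-yl)-2,6-dioxabicyclo[3.2.2]nonan-9-yl acetate | C#CC[C@H]1O[C@H]2C[C@H](C(=O)CC)O[C@@H]1C[C@@H]2OC(C)=O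
F4 | step 10 | (1R,3R,5S,7R,9S)-3-[(1R)-1-hydroxypropyl]-7-(prop-2-yn-1-yl)-2,6-dioxabicyclo[3.2.2]nonan-9-yl acetate | C#CC[C@H]1O[C@H]2C[C@H]([C@H](O)CC)O[C@@H]1C[C@@H]2OC(C)=O
F5 | step 12 | (1R,3R,5R,6R,8R)-3-[(1S)-1-bromopropyl]-8-(prop-2-yn-1-yl)-2,7-dioxabicyclo[4.2.1]nonan-5-ol | C#CC[C@H]1O[C@@H]2C[C@H]1O[C@@H]([C@@H](Br)CC)C[C@H]2O
F6 | step 12 | (1R,3R,6R,8R)-3-[(1S)-1-bromopropyl]-8-(prop-2-yn-1-yl)-2,7-dioxabicyclo[4.2.1]nonan-5-one | C#CC[C@H]1O[C@@H]2C[C@H]1O[C@@H]([C@@H](Br)CC)CC2=O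
F7 | step 12 | (1R,3R,5S,6R,8R)-3-[(1S)-1-bromopropyl]-8-(prop-2-yn-1-yl)-2,7-dioxabicyclo[4.2.1]nonan-5-ol | C#CC[C@H]1O[C@@H]2C[C@H]1O[C@@H]([C@@H](Br)CC)C[C@@H]2O
F8 | step 5 | (2R,3S,6S)-6-[(2E)-pent-2-en-1-yl]-2-(prop-2-yn-1-yl)-3,6-dihydro-2H-pyran-3-ol | C#CC[C@H]1O[C@@H](C/C=C/CC)C=C[C@@H]1O
F9 | step 5 | (2R,3R,6S)-6-[(2E)-pent-2-en-1-yl]-2-(prop-2-yn-1-yl)-3,6-dihydro-2H-pyran-3-yl 4-nitrobenzoate | C#CC[C@H]1O[C@@H](C/C=C/CC)C=C[C@H]1OC(=O)c1ccc(cc1)[N+](=O)[O-]
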